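- The south-west run reads 8.7 % of target at 3.00 h and the north run 1.6 %, but these are percentages of very different charges.
- Multiplied out, the south-west, south-east and north runs hold c(target) = 1.57 mM, 1.74 mM and 1.92 mM, though the charge runs from 0.018 M to 0.12 M.
- So we freeze c(target) as independent of the charge, with a mean of 1.74 mM at that time, and read a yield as c(target) divided by the charge.

| flask | solid substrate | remark | time |
|---|---|---|---|
| south-west | 0.018 M | run made earlier |  |
| south-east | 0.058 M | run made earlier |  |
| north | 0.12 M | run made earlier |  |
| autumn | 0.060 M |  | 6.0 h |
| dusk | 0.15 M |  | 6.0 h |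
| dawn | 0.020 M |  | 6.0 h |
| midnight | 0.042 M |  | 6.0 h |

- south-west (time / h: target / %): 0.667: 0.8; 1.33: 2.4; 2.00: 4.4; 2.50: 6.7; 3.00: 8.7
- south-east (time / h: target / %): 0.250: 0.2; 0.417: 0; 0.833: 0; 1.50: 0.4; 3.00: 3.0
- north (time / h: target / %): 0.667: 0.7; 1.33: 0.1; 2.00: 1.0; 2.50: 1.0; 3.00: 1.6

(each reading ± 0.3 percentage points)

- at the start none of the solid substrate is in solution
- what has only dissolved of solid substrate counts as not reacted
- a reading or a percentage of target counts all its forms, free or not

- the flasks put in order of amount of target, in percent of the solid substrate charged, best first, at 6.0 h (autumn / dusk / dawn / midnight)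
- the amount of target, in percent of the solid substrate charged of the flask you put first, at 6.0 h
- the amount of target, in percent of the solid substrate charged of the flask you put last, at 6.0 h

Our own ladder of times, from the shortest to the longest:

- First comes a hold-up. The south-west readings from 2.00 h to 3.00 h give a pace of 0.774 mM h⁻¹, and a line at that pace through our mean starts near 0.749 h.
- Next comes the straight line, zero order in the charge. At 6.0 h it stands at 4.06 mM, and this c(target) is the charge-free output.
- Last comes the end of the charge. At this pace dawn, the smallest charge, lasts 25.8 h and dusk 194 h, both longer than the time asked, so we keep the line.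
- Dividing the output by each charge, we reckon dawn 20.3 %, midnight 9.68 %, autumn 6.77 % and dusk 2.71 %.

The forecast:

- It gives dawn > midnight > autumn > dusk, with 21 % and 2.8 %, on this ground: “Target formed is therefore almost independent of charge”. It takes 4.2 mM, a little above our 4.06 mM.

The simulation gives dawn > midnight > autumn > dusk, with 21.0 % and 2.81 %.

    starting material → target (k = 0.400 h⁻¹)
    solid substrate ⇌ starting material, rate k2*(cs2 - [starting material]) while solid is left; crystals form when [starting material] > cs2 (solubility = 14.0 mM, k = 0.110 h⁻¹)
    crystals ⇌ target, rate k3*(cs3 - [target]) while solid is left; crystals form when [target] > cs3 (solubility = 2.30 mM, k = 20.0 h⁻¹)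
    starting material + target ⇌ idle adduct, settled at all times (K = 280 M⁻¹)

Dawn and dusk hold one output, 4.21 mM and 4.21 mM, against our 4.06 mM. The main reason dusk stays low is the low solubility of starting material, which also sets how fast it dissolves: without it, dusk reaches 73.8 % instead of 2.81 %. Carried back along the line to 1.5 h, the output gives dawn 2.91 %, and dawn read at that time holds 2.61 %.

The numbers in the tables stem from a simulated flask for an exercise; the scatter is artificial.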